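**Plan**
Retrosynthesis: the cuts come in this order: the C5–alkenyl bond (Suzuki–Miyaura), C5–B back to C5–H, O1–C7a of the dihydrofuran ring, the C2–O1/C3–H pair (hydroboration of a C2=C3 alkene), C3–C3a (Suzuki–Miyaura), and the veratryl–C2 bond (Sonogashira).
Enabling feature: in ring A, C7a carries O1 and lies between C7 (OMe) and C3a (which bears C3). A fluorine on C7a therefore has no ortho hydrogen, so an alkoxide on C2 can replace it by addition–elimination and no aryne can form.
Forward: the open chain veratryl–C2–C3(CH3)–aryl is built in steps 1–3 and turned into the alcohol in step 4. The only new ring, O1–C2–C3–C3a–C7a, closes in step 5, and the C5 side chain is added in steps 6 and 7.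
Stereochemistry: syn borylcupration of the alkyne and a stereoretentive coupling give the (E)-alkene. Syn hydroboration converts that geometry into the relative configuration that becomes trans-C2/C3. Monoisopinocampheylborane made from (−)-α-pinene sets the absolute configuration, and the side-chain (E) geometry comes with the iodide.

Key step: step 5

Assumption: the face selectivity of monoisopinocampheylborane toward 6 is taken to follow that known for 1-arylcycloalkenes, which calls for the reagent from (−)-α-pinene. If 6 responds in the opposite sense, the reagent from (+)-α-pinene is used and nothing else changes.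

Step 1
Reactants: 1 4-bromo-1,2-dimethoxybenzene; 2 propyne
Product: 3 1,2-dimethoxy-4-(prop-1-yn-1-yl)benzene
Conditions: PdCl2(PhCN)2 (3 mol %), [HP(t-Bu)3]BF4 (6 mol %), CuI (2 mol %), i-Pr2NH (1.5 equiv), propyne (1.5 equiv, solution in THF), 1,4-dioxane, rt, closed vessel
Reagents that add atoms: none
Why: Sonogashira coupling, in which the bulky electron-rich phosphine lets zerovalent palladium insert into the electron-rich aryl bromide at room temperature, so the volatile alkyne stays in solution.

Step 2
Reactants: 3 1,2-dimethoxy-4-(prop-1-yn-1-yl)benzene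
Product: 4 2-[(Z)-1-(3,4-dimethoxyphenyl)prop-1-en-2-yl]-4,4,5,5-tetramethyl-1,3,2-dioxaborolane
Conditions: CuCl (5 mol %), P(p-tol)3 (6 mol %), NaOt-Bu (15 mol %), B2pin2 (1.1 equiv), MeOH (2 equiv), THF, rt
Reagents that add atoms: bis(pinacolato)diboron, CC1(C)OB(OC1(C)C)B1OC(C)(C)C(C)(C)O1
Why: copper-catalysed formal hydroboration (borylcupration–protonation), in which the copper boryl adds syn with copper on the aryl-bearing carbon and boron on the methyl-bearing carbon, and methanol protonates the C–Cu bond with retention, leaving aryl and methyl cis.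

Step 3
Reactants: 4 2-[(Z)-1-(3,4-dimethoxyphenyl)prop-1-en-2-yl]-4,4,5,5-tetramethyl-1,3,2-dioxaborolane; 5 1-bromo-2-fluoro-3-methoxybenzene
Product: 6 1-[(E)-1-(3,4-dimethoxyphenyl)prop-1-en-2-yl]-2-fluoro-3-methoxybenzene
Conditions: Pd(dppf)Cl2 (3 mol %), K3PO4 (3 equiv), 1,4-dioxane/H2O 5:1, 80 °C
Reagents that add atoms: none
Why: Suzuki–Miyaura coupling keeps the configuration at the alkenyl carbon, so the fluoroaryl group takes the place of boron, trans to the veratryl group, and the (E)-alkene should form as a single isomer.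

Step 4
Reactants: 6 1-[(E)-1-(3,4-dimethoxyphenyl)prop-1-en-2-yl]-2-fluoro-3-methoxybenzene
Product: 8 (1S,2S)-1-(3,4-dimethoxyphenyl)-2-(2-fluoro-3-methoxyphenyl)propan-1-ol, via isopinocampheyl(alkyl)borane 7 (not isolated)
Conditions: (IpcBH2)2·TMEDA [from (−)-α-pinene], BF3·OEt2, THF, rt, filter; 6, −25 → 0 °C; then 3 M NaOH, 30% H2O2, 0 °C → rt
Reagents that add atoms: hydrogen peroxide, OO
Why: Brown asymmetric hydroboration–oxidation of an aryl-substituted trisubstituted alkene, in which boron adds to the less substituted alkene carbon and hydrogen to the methyl-bearing one from the same face, so the (E) geometry fixes the relative configuration of C1 and C2, the isopinocampheyl group on boron chooses the face and thereby the absolute configuration, and alkaline peroxide replaces boron by oxygen with retention.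

Step 5
Reactants: 8 (1S,2S)-1-(3,4-dimethoxyphenyl)-2-(2-fluoro-3-methoxyphenyl)propan-1-ol
Product: 10 (2S,3S)-2-(3,4-dimethoxyphenyl)-7-methoxy-3-methyl-2,3-dihydro-1-benzofuran, via potassium alkoxide 9 (not isolated)
Conditions: KH (1.2 equiv), 1,4-dioxane/DMPU 4:1, rt, then 100 °C, argon
Reagents that add atoms: none
Why: KH deprotonates 8 irreversibly to the potassium alkoxide 9, whose oxygen adds to the fluorine-bearing carbon (the future C7a) and expels fluoride by addition–elimination through a Meisenheimer-type adduct or its concerted variant. The closest known reaction type is the base-induced cyclisation of 2-(2-fluoroaryl)ethanols to 2,3-dihydrobenzofurans, which also runs on rings without nitro or carbonyl activation. The one ring formed, O1–C2–C3–C3a–C7a, closes in the 5-exo-trig mode, helped by the high effective molarity of an alkoxide held three atoms from the ipso carbon. No stereocentre is created and no bond to C1 or C2 of 8 is broken, so these centres become C2 and C3 of 10 unchanged and place the aryl and methyl groups trans. The step needs ipso substitution in preference to aryne formation, ether cleavage and epimerisation, and the substrate secures this because the fluorine is flanked by C3a and by the methoxy carbon C7 and so has no ortho hydrogen, because fluoride is the only leaving group suited to addition–elimination, and because the ortho methoxy group withdraws inductively and can hold the potassium ion beside the fluorine. Once hydrogen has left, no base stronger than the alkoxide remains, so the benzylic C–H bonds at C2 and C3 are not at risk.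

Step 6
Reactants: 10 (2S,3S)-2-(3,4-dimethoxyphenyl)-7-methoxy-3-methyl-2,3-dihydro-1-benzofuran
Product: 11 2-[(2S,3S)-2-(3,4-dimethoxyphenyl)-7-methoxy-3-methyl-2,3-dihydro-1-benzofuran-5-yl]-4,4,5,5-tetramethyl-1,3,2-dioxaborolane
Conditions: [Ir(OMe)(cod)]2 (1.5 mol %), dtbpy (3 mol %), B2pin2 (1.1 equiv), THF, 80 °C, sealed tube
Reagents that add atoms: bis(pinacolato)diboron, CC1(C)OB(OC1(C)C)B1OC(C)(C)C(C)(C)O1
Why: iridium-catalysed C–H borylation is governed by sterics, and C5–H is the only aromatic C–H of 10 with hydrogen on both neighbouring carbons (C4, C6, C2', C5' and C6' each lie next to a substituent), as in the known 5-borylation of 1,2,3-trisubstituted benzenes.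

Step 7
Reactants: 11 2-[(2S,3S)-2-(3,4-dimethoxyphenyl)-7-methoxy-3-methyl-2,3-dihydro-1-benzofuran-5-yl]-4,4,5,5-tetramethyl-1,3,2-dioxaborolane; 12 (E)-3-iodoprop-2-en-1-ol
Product: 13 (E)-3-[(2S,3S)-2-(3,4-dimethoxyphenyl)-7-methoxy-3-methyl-2,3-dihydro-1-benzofuran-5-yl]prop-2-en-1-ol (target)
Conditions: Pd(dppf)Cl2 (5 mol %), K3PO4 (3 equiv), THF/H2O 5:1, 40 °C, dark
Reagents that add atoms: none
Why: Suzuki–Miyaura coupling of an aryl boronate with an alkenyl iodide keeps the (E) geometry, tolerates the free hydroxyl group and runs under conditions too mild to affect C2 or C3.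

**Compound list**
1 | 4-bromo-1,2-dimethoxybenzene | COc1ccc(Br)cc1OC | starting material
2 | propyne | CC#C | starting material
3 | 1,2-dimethoxy-4-(prop-1-yn-1-yl)benzene | CC#Cc1ccc(OC)c(OC)c1 | intermediate
4 | 2-[(Z)-1-(3,4-dimethoxyphenyl)prop-1-en-2-yl]-4,4,5,5-tetramethyl-1,3,2-dioxaborolane (aryl and methyl cis) | C/C(B1OC(C)(C)C(C)(C)O1)=C\c1ccc(OC)c(OC)c1 | intermediate
5 | 1-bromo-2-fluoro-3-methoxybenzene | COc1cccc(Br)c1F | starting material
6 | 1-[(E)-1-(3,4-dimethoxyphenyl)prop-1-en-2-yl]-2-fluoro-3-methoxybenzene (the two aryl groups trans) | C/C(c1cccc(OC)c1F)=C\c1ccc(OC)c(OC)c1 | intermediate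
7 | (isopinocampheyl)[(1S,2R)-1-(3,4-dimethoxyphenyl)-2-(2-fluoro-3-methoxyphenyl)propyl]borane (Ipc from (−)-α-pinene; boron stands where the OH of 8 will stand) | COc1ccc([C@H]([C@@H](C)c2cccc(OC)c2F)B[C@H]3C[C@H]4C[C@@H]([C@@H]3C)C4(C)C)cc1OC | intermediate
8 | (1S,2S)-1-(3,4-dimethoxyphenyl)-2-(2-fluoro-3-methoxyphenyl)propan-1-ol (OH and CH3 anti when the aryl–C1–C2–aryl chain is drawn as a zigzag) | COc1ccc([C@H]([C@@H](C)c2cccc(OC)c2F)O)cc1OC | intermediate
9 | potassium (1S,2S)-1-(3,4-dimethoxyphenyl)-2-(2-fluoro-3-methoxyphenyl)propan-1-olate | COc1ccc([C@H]([C@@H](C)c2cccc(OC)c2F)[O-])cc1OC.[K+] | intermediate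
10 | (2S,3S)-2-(3,4-dimethoxyphenyl)-7-methoxy-3-methyl-2,3-dihydro-1-benzofuran (trans) | COc1ccc([C@H]2Oc3c(OC)cccc3[C@@H]2C)cc1OC | intermediate
11 | 2-[(2S,3S)-2-(3,4-dimethoxyphenyl)-7-methoxy-3-methyl-2,3-dihydro-1-benzofuran-5-yl]-4,4,5,5-tetramethyl-1,3,2-dioxaborolane | COc1ccc([C@H]2Oc3c(OC)cc(B4OC(C)(C)C(C)(C)O4)cc3[C@@H]2C)cc1OC | intermediate
12 | (E)-3-iodoprop-2-en-1-ol | OC/C=C/I | starting material
13 | (E)-3-[(2S,3S)-2-(3,4-dimethoxyphenyl)-7-methoxy-3-methyl-2,3-dihydro-1-benzofuran-5-yl]prop-2-en-1-ol | COc1ccc([C@H]2Oc3c(OC)cc(/C=C/CO)cc3[C@@H]2C)cc1OC | target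

Total steps: 7. Longest linear sequence: 7 steps (1 → 3 → 4 → 6 → 8 → 10 → 11 → 13).

**Steps most likely to fail**

Step 5 (ring closure). The arene of 9 carries no acceptor group, so addition of the alkoxide may be slow. At the temperature then needed, demethylation of the aryl methyl ethers or hydride loss from the benzylic alkoxide may compete.
- Fallback: the same O1–C7a bond is made by an intramolecular Buchwald–Hartwig etherification of an aryl chloride. The mechanism changes from addition–elimination to oxidative addition and reductive elimination.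
- It sets out from 4, which is coupled as in step 3, at the C–Br bond only, with purchased 1-bromo-2-chloro-3-methoxybenzene F1. This should give 2-chloro-1-[(E)-1-(3,4-dimethoxyphenyl)prop-1-en-2-yl]-3-methoxybenzene F2.
- Hydroboration as in step 4 leads through the chloro isopinocampheyl(alkyl)borane F3 to (1S,2S)-2-(2-chloro-3-methoxyphenyl)-1-(3,4-dimethoxyphenyl)propan-1-ol F4.
- Pd(OAc)2, t-BuXPhos and Cs2CO3 in toluene at 90 °C should close the ring with both stereocentres untouched. The route is rejoined at 10.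

Step 4 (asymmetric hydroboration). The diaryl-substituted alkene is hindered, so addition may be slow and the facial selectivity modest. Loss of α-pinene from the reagent would also let achiral borane take part and erode the enantiomeric purity.
- Fallback: reagent control is given up and the absolute configuration comes from a resolution, while the relative configuration still comes from syn addition.
- It sets out from 6. BH3·SMe2 in THF should give the racemic syn adduct [1-(3,4-dimethoxyphenyl)-2-(2-fluoro-3-methoxyphenyl)propyl]borane F5, and NaOH/H2O2 the racemic (1RS,2RS)-1-(3,4-dimethoxyphenyl)-2-(2-fluoro-3-methoxyphenyl)propan-1-ol F6.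
- Esterification with (S)-2-methoxy-2-phenylacetic acid (DCC, DMAP, CH2Cl2) gives two diastereomers, the (S)-2-methoxy-2-phenylacetate of the (1S,2S)-alcohol F7 and the (S)-2-methoxy-2-phenylacetate of the (1R,2R)-alcohol F8. They are separated by chromatography or crystallisation.
- LiOH in THF/H2O cleaves F7, and the route is rejoined at 8.

Step 6 (C–H borylation). Compound 10 holds two electron-rich arenes. The catalyst may also attack C–H bonds next to a methoxy group (C6, C5') or borylate twice, giving regioisomers that are hard to separate. The C5–H bond, para to O1, is also electronically slow.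
- Fallback: the C5 handle is installed on the single-ring bromide before the two arenes are joined.
- It sets out from 5. Borylation under the conditions of step 6 should give 2-(3-bromo-4-fluoro-5-methoxyphenyl)-4,4,5,5-tetramethyl-1,3,2-dioxaborolane F9. CuCl2 in MeOH/H2O at 90 °C then converts it into 1-bromo-5-chloro-2-fluoro-3-methoxybenzene F10.
- Coupling with 4 as in step 3, at the C–Br bond only, gives 5-chloro-1-[(E)-1-(3,4-dimethoxyphenyl)prop-1-en-2-yl]-2-fluoro-3-methoxybenzene F11.
- Hydroboration as in step 4 leads through the 5-chloro isopinocampheyl(alkyl)borane F12 to (1S,2S)-2-(5-chloro-2-fluoro-3-methoxyphenyl)-1-(3,4-dimethoxyphenyl)propan-1-ol F13.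
- KH as in step 5 gives, through the potassium alkoxide of the 5-chloro alcohol F14, (2S,3S)-5-chloro-2-(3,4-dimethoxyphenyl)-7-methoxy-3-methyl-2,3-dihydro-1-benzofuran F15. The chlorine para to fluorine should help this closure slightly.
- Miyaura borylation (Pd2(dba)3, XPhos, B2pin2, KOAc, 1,4-dioxane, 100 °C) rejoins the route at 11.

**Further compounds**
F1 | step 5 | 1-bromo-2-chloro-3-methoxybenzene (purchased) | COc1cccc(Br)c1Cl
F2 | step 5 | 2-chloro-1-[(E)-1-(3,4-dimethoxyphenyl)prop-1-en-2-yl]-3-methoxybenzene | C/C(c1cccc(OC)c1Cl)=C\c1ccc(OC)c(OC)c1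
F3 | step 5 | chloro isopinocampheyl(alkyl)borane (chloro analogue of 7) | COc1ccc([C@H]([C@@H](C)c2cccc(OC)c2Cl)B[C@H]3C[C@H]4C[C@@H]([C@@H]3C)C4(C)C)cc1OC
F4 | step 5 | (1S,2S)-2-(2-chloro-3-methoxyphenyl)-1-(3,4-dimethoxyphenyl)propan-1-ol | COc1ccc([C@H]([C@@H](C)c2cccc(OC)c2Cl)O)cc1OC
F5 | step 4 | racemic syn adduct [1-(3,4-dimethoxyphenyl)-2-(2-fluoro-3-methoxyphenyl)propyl]borane | COc1ccc([C@H]([C@@H](C)c2cccc(OC)c2F)B)cc1OC.COc1ccc([C@@H]([C@H](C)c2cccc(OC)c2F)B)cc1OC
F6 | step 4 | racemic (1RS,2RS)-1-(3,4-dimethoxyphenyl)-2-(2-fluoro-3-methoxyphenyl)propan-1-ol | COc1ccc([C@H]([C@@H](C)c2cccc(OC)c2F)O)cc1OC.COc1ccc([C@@H]([C@H](C)c2cccc(OC)c2F)O)cc1OC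
F7 | step 4 | (S)-2-methoxy-2-phenylacetate of the (1S,2S)-alcohol | COc1ccc([C@H]([C@@H](C)c2cccc(OC)c2F)OC(=O)[C@@H](OC)c2ccccc2)cc1OC
F8 | step 4 | (S)-2-methoxy-2-phenylacetate of the (1R,2R)-alcohol | COc1ccc([C@@H]([C@H](C)c2cccc(OC)c2F)OC(=O)[C@@H](OC)c2ccccc2)cc1OC
F9 | step 6 | 2-(3-bromo-4-fluoro-5-methoxyphenyl)-4,4,5,5-tetramethyl-1,3,2-dioxaborolane | COc1cc(B2OC(C)(C)C(C)(C)O2)cc(Br)c1F
F10 | step 6 | 1-bromo-5-chloro-2-fluoro-3-methoxybenzene | COc1cc(Cl)cc(Br)c1F
F11 | step 6 | 5-chloro-1-[(E)-1-(3,4-dimethoxyphenyl)prop-1-en-2-yl]-2-fluoro-3-methoxybenzene | C/C(c1cc(Cl)cc(OC)c1F)=C\c1ccc(OC)c(OC)c1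
F12 | step 6 | 5-chloro isopinocampheyl(alkyl)borane (5-chloro analogue of 7) | COc1ccc([C@H]([C@@H](C)c2cc(Cl)cc(OC)c2F)B[C@H]3C[C@H]4C[C@@H]([C@@H]3C)C4(C)C)cc1OC
F13 | step 6 | (1S,2S)-2-(5-chloro-2-fluoro-3-methoxyphenyl)-1-(3,4-dimethoxyphenyl)propan-1-ol | COc1ccc([C@H]([C@@H](C)c2cc(Cl)cc(OC)c2F)O)cc1OC
F14 | step 6 | potassium alkoxide of the 5-chloro alcohol | COc1ccc([C@H]([C@@H](C)c2cc(Cl)cc(OC)c2F)[O-])cc1OC.[K+]
F15 | step 6 | (2S,3S)-5-chloro-2-(3,4-dimethoxyphenyl)-7-methoxy-3-methyl-2,3-dihydro-1-benzofuran | COc1ccc([C@H]2Oc3c(OC)cc(Cl)cc3[C@@H]2C)cc1OC
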